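**Plan**
- **Cuts, in order:** the hydroxyquinone goes back to a 2,3,5,6-tetramethoxyphenyl ring, C4=CH2 to a C4 carbinol, and C9-CH3 to C9-CHO. After C6=C7 is added, bonds C5–C10 and C8–C9 are cut, and last the C1–C10 bond of the open chain.
- **Enabling feature:** in ring B (C5–C10) the four neighbouring atoms C8, C9, C10 and C5 are all stereogenic, with C9 and C10 both quaternary. Ring A (C1–C5, C10) shares the C5–C10 edge, so a cyclohexene retron with C6=C7 opens both rings to one acyclic trienal.
- **Forward:** sorbaldehyde plus an allyl unit gives the C1–C8 chain. Tetramethoxybenzaldehyde plus ethyl acetoacetate gives the C9/C10 enol triflate. A B-alkyl Suzuki–Miyaura coupling joins them at C1–C10, rings A and B close together in one intramolecular Diels–Alder reaction, and the quinone is unmasked last.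
- **Stereochemistry:** C4 (R) comes from a Brown allylation and is the only reagent-controlled centre. The E,E-diene and (2E)-enal geometries, an endo formyl group and an equatorial C4 silyloxy group translate it into C5, C8, C9 and C10. C4 is then erased as the methylene carbon.

Key step: step 10

Remark (assumption): skeleton numbering is ring A = C1–C5 + C10, ring B = C5–C10, C11 = benzylic CH2. β is the face of the C10 methyl group, Ar = 2,3,5,6-tetramethoxyphenyl, TBS = tert-butyldimethylsilyl. Compounds 1, 5 and 8 are taken to be purchasable.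

Step 1
Reactants: 1 (2E,4E)-hexa-2,4-dienal (sorbaldehyde)
Product: 3 (4R,5E,7E)-nona-1,5,7-trien-4-ol, via diisopinocampheylborinate ester 2 (not isolated)
Conditions: (+)-Ipc2BOMe [from (−)-α-pinene], allylMgBr, Et2O, −78 °C → rt; 1, −78 °C; then NaOH, H2O2, rt
Reagents that add atoms: allylmagnesium bromide, C=CC[Mg]Br
Why: Brown allylation, in which the allylborane adds 1,2 to the dienal through a closed Zimmerman–Traxler chair and the isopinocampheyl groups derived from (−)-α-pinene select the aldehyde face that gives the (4R)-carbinol, the centre that later steers the cycloaddition.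

Step 2
Reactants: 3 (4R,5E,7E)-nona-1,5,7-trien-4-ol
Product: 4 tert-butyldimethyl[(4R,5E,7E)-nona-1,5,7-trien-4-yloxy]silane
Conditions: TBSCl, imidazole, DMF, rt
Reagents that add atoms: tert-butyldimethylsilyl chloride, CC(C)(C)[Si](C)(C)Cl
Why: Imidazole-promoted O-silylation of a secondary alcohol leaves C4 untouched and gives a bulky, weakly Lewis-basic ether that tolerates the borane, hydride and aluminium reagents to come.

Step 3
Reactants: 5 1,2,4,5-tetramethoxybenzene
Product: 7 2,3,5,6-tetramethoxybenzaldehyde, via 2,3,5,6-tetramethoxyphenyllithium 6 (not isolated)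
Conditions: n-BuLi, THF, 0 °C; DMF, 0 °C → rt; H2O
Reagents that add atoms: N,N-dimethylformamide, CN(C)C=O
Why: Directed ortho-lithiation at the CH flanked by two methoxy groups, followed by formylation of the aryllithium with DMF, is standard for this arene, and the two free positions are equivalent.

Step 4
Reactants: 7 2,3,5,6-tetramethoxybenzaldehyde; 8 ethyl acetoacetate
Product: 9 ethyl 2-acetyl-3-(2,3,5,6-tetramethoxyphenyl)prop-2-enoate (E/Z mixture)
Conditions: piperidine (cat.), AcOH (cat.), toluene, reflux, Dean–Stark trap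
Reagents that add atoms: none
Why: Knoevenagel condensation through the piperidinium iminium ion with azeotropic removal of water, where the alkene geometry does not matter because the double bond is saturated in the next step.

Step 5
Reactants: 9 ethyl 2-acetyl-3-(2,3,5,6-tetramethoxyphenyl)prop-2-enoate
Product: 10 ethyl 3-oxo-2-(2,3,5,6-tetramethoxybenzyl)butanoate (racemic)
Conditions: H2 (1 atm), Pd/C, EtOAc, rt
Reagents that add atoms: none
Why: Catalytic hydrogenation saturates the electron-poor alkene and spares the ketone, ester and arene, and the new α-centre is configurationally labile and is erased in step 6.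

Step 6
Reactants: 10 ethyl 3-oxo-2-(2,3,5,6-tetramethoxybenzyl)butanoate
Product: 11 ethyl (2E)-2-(2,3,5,6-tetramethoxybenzyl)-3-(trifluoromethylsulfonyloxy)but-2-enoate
Conditions: Tf2O, aq Me4NOH, toluene, 0–5 °C
Reagents that add atoms: trifluoromethanesulfonic anhydride, O=S(=O)(OS(=O)(=O)C(F)(F)F)C(F)(F)F
Why: Stereoselective enol triflation of a 2-substituted acetoacetate under Schotten–Baumann-type conditions, where the non-chelating ammonium enolate takes the dipole-minimised shape with O− anti to the ester carbonyl, so O-sulfonylation should give the (E)-triflate (OTf cis to CH2Ar) and any Z isomer can be removed by chromatography.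

Step 7
Reactants: 4 tert-butyldimethyl[(4R,5E,7E)-nona-1,5,7-trien-4-yloxy]silane; 11 ethyl (2E)-2-(2,3,5,6-tetramethoxybenzyl)-3-(trifluoromethylsulfonyloxy)but-2-enoate
Product: 13 ethyl (2E,7R,8E,10E)-7-(tert-butyldimethylsilyloxy)-3-methyl-2-(2,3,5,6-tetramethoxybenzyl)dodeca-2,8,10-trienoate, via B-alkyl-9-borabicyclononane 12 (not isolated)
Conditions: 9-BBN, THF, 0 °C → rt; then 11, Pd(dppf)Cl2 (cat.), K3PO4, DMF, 50 °C
Reagents that add atoms: none
Why: 9-BBN hydroborates the monosubstituted alkene far faster than the 1,4-disubstituted diene, and the B-alkyl Suzuki–Miyaura coupling replaces the triflate with retention, so the chain ends up cis to CH2Ar and trans to the ester.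

Step 8
Reactants: 13 ethyl (2E,7R,8E,10E)-7-(tert-butyldimethylsilyloxy)-3-methyl-2-(2,3,5,6-tetramethoxybenzyl)dodeca-2,8,10-trienoate
Product: 14 (2E,7R,8E,10E)-7-(tert-butyldimethylsilyloxy)-3-methyl-2-(2,3,5,6-tetramethoxybenzyl)dodeca-2,8,10-trien-1-ol
Conditions: i-Bu2AlH, CH2Cl2, −78 °C; aq potassium sodium tartrate
Reagents that add atoms: none
Why: 1,2-Reduction of an enoate with i-Bu2AlH gives the allylic alcohol without touching alkene geometry, silyl ether or diene.

Step 9
Reactants: 14 (2E,7R,8E,10E)-7-(tert-butyldimethylsilyloxy)-3-methyl-2-(2,3,5,6-tetramethoxybenzyl)dodeca-2,8,10-trien-1-ol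
Product: 15 (2E,7R,8E,10E)-7-(tert-butyldimethylsilyloxy)-3-methyl-2-(2,3,5,6-tetramethoxybenzyl)dodeca-2,8,10-trienal
Conditions: MnO2, CH2Cl2, rt
Reagents that add atoms: none
Why: Heterogeneous allylic oxidation with MnO2 is neutral, so neither the enal geometry nor the dienylic silyl ether should be disturbed.

Step 10
Reactants: 15 (2E,7R,8E,10E)-7-(tert-butyldimethylsilyloxy)-3-methyl-2-(2,3,5,6-tetramethoxybenzyl)dodeca-2,8,10-trienal
Product: 16 (1S,2S,4aR,5R,8aS)-5-(tert-butyldimethylsilyloxy)-2,8a-dimethyl-1-(2,3,5,6-tetramethoxybenzyl)-1,2,4a,5,6,7,8,8a-octahydronaphthalene-1-carbaldehyde (skeleton: trans-fused; C4 α-OTBS; C5 α-H; C8 β-CH3; C9 β-CHO and α-CH2Ar; C10 β-CH3; C6=C7)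
Conditions: Me2AlCl, CH2Cl2, −78 °C → 0 °C
Reagents that add atoms: none
Why: Binding of Me2AlCl to the formyl oxygen lowers the LUMO of the C9=C10 enal, and the diene C5=C6–C7=C8 adds suprafacially in a concerted but asynchronous [4+2] event in which the C5–C10 bond at the enal β-carbon runs ahead of C8–C9. The closest known reaction type is the Lewis-acid-promoted type 1 intramolecular Diels–Alder reaction of 7-silyloxy-2,8,10-trienals, applied here to a fully substituted dienophile. Ring A closes as a six-membered carbocycle in the fused mode through bond C5–C10 with the C1–C4 tether folded as a chair, and ring B closes as the new cyclohexene through both new bonds with the π bond relocated to C6=C7. C5 and C8 follow from the E,E-diene (C4 and the C8 methyl are both outside groups and end up cis), C9 and C10 follow from the (2E)-enal (formyl and C10 methyl stay cis), and the endo formyl group puts both pairs on the β face, which makes C10-CH3 and C5-H trans. The step needs endo and π-facial selectivity: the endo mode is favoured by the complexed formyl group and by the much larger geminal benzyl group, which must take the exo position, and the face is chosen by the (4R)-silyloxy group staying equatorial on the chair-like tether. The weakly Lewis-basic silyl ether and the low temperature are meant to hold back ionisation of the dienylic C4–O bond.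

Step 11
Reactants: 16 octalin aldehyde
Product: 17 (1S,2S,4aR,5R,8aS)-5-(tert-butyldimethylsilyloxy)-2,8a-dimethyl-1-(2,3,5,6-tetramethoxybenzyl)decahydronaphthalene-1-carbaldehyde
Conditions: H2 (1 atm), Pd/C, EtOAc, rt
Reagents that add atoms: none
Why: Catalytic hydrogenation of the only C=C bond, a cis-disubstituted ring alkene, creates no stereocentre and spares the hindered aldehyde, the arene and the silyl ether.

Step 12
Reactants: 17 decalin aldehyde
Product: 18 (E)-N-tosylhydrazone of 17
Conditions: TsNHNH2, EtOH, reflux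
Reagents that add atoms: 4-methylbenzenesulfonohydrazide, Cc1ccc(cc1)S(=O)(=O)NN
Why: Condensation of an aldehyde with tosylhydrazide, the first half of a Caglioti reduction, is feasible even at a neopentyl formyl group because the carbonyl carbon itself carries only hydrogen.

Step 13
Reactants: 18 (E)-N-tosylhydrazone of 17
Product: 20 (4R,5R,8S,9R,10S)-4-(tert-butyldimethylsilyloxy)-8,9,10-trimethyl-9-(2,3,5,6-tetramethoxybenzyl)-trans-decalin (skeleton numbering), via N-boryl tosylhydrazine 19 (not isolated)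
Conditions: catecholborane, CHCl3, 0 °C → rt; then NaOAc·3H2O, reflux
Reagents that add atoms: none
Why: Caglioti-type reduction in which catecholborane hydroborates the C=N bond, acetate-triggered loss of sulfinate gives the diazene, and loss of N2 leaves the C9 methyl group, with alkene-forming side paths excluded because quaternary C9 has no hydrogen and with C9 keeping its geometry.

Step 14
Reactants: 20 C9-methyl silyl ether
Product: 21 (4R,5R,8S,9R,10S)-8,9,10-trimethyl-9-(2,3,5,6-tetramethoxybenzyl)-trans-decalin-4-ol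
Conditions: Bu4NF, THF, rt → 50 °C
Reagents that add atoms: none
Why: Fluoride-induced desilylation is selective for the Si–O bond and leaves the aryl methyl ethers and all stereocentres alone.

Step 15
Reactants: 21 decalin-4-ol
Product: 22 (5R,8S,9R,10S)-8,9,10-trimethyl-9-(2,3,5,6-tetramethoxybenzyl)-trans-decalin-4-one
Conditions: Dess–Martin periodinane, NaHCO3, CH2Cl2, 0 °C → rt
Reagents that add atoms: none
Why: Buffered Dess–Martin oxidation is near neutral, so C5, now α to the ketone, should not enolise, and the auxiliary C4 centre is removed as planned.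

Step 16
Reactants: 22 decalin-4-one
Product: 23 (5S,8S,9R,10S)-8,9,10-trimethyl-4-methylidene-9-(2,3,5,6-tetramethoxybenzyl)-trans-decalin
Conditions: Zn, CH2Br2, TiCl4, THF–CH2Cl2, 0 °C → rt
Reagents that add atoms: dibromomethane, BrCBr
Why: Takai–Lombardo methylenation uses a non-basic gem-dimetallic reagent and is preferred to a phosphorus ylide, because epimerisation at C5 to the cis-decalone would relieve the 1,3-diaxial C8/C10 methyl contact and must be denied a chance.

Step 17
Reactants: 23 methylidene decalin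
Product: 24 2,5-dimethoxy-3-{[(1R,2S,4aS,8aS)-1,2,8a-trimethyl-5-methylidenedecahydronaphthalen-1-yl]methyl}cyclohexa-2,5-diene-1,4-dione
Conditions: (NH4)2Ce(NO3)6, MeCN–H2O, 0 °C
Reagents that add atoms: water, O
Why: Oxidative demethylation of a hydroquinone dimethyl ether with (NH4)2Ce(NO3)6 gives the para-quinone, the two para pairs of methoxy groups being related by the symmetry of the ring so that one dimethoxyquinone results, and an isolated 1,1-disubstituted alkene tolerates this reagent.

Step 18
Reactants: 24 dimethoxyquinone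
Product: 25 2-hydroxy-5-methoxy-3-{[(1R,2S,4aS,8aS)-1,2,8a-trimethyl-5-methylidenedecahydronaphthalen-1-yl]methyl}cyclohexa-2,5-diene-1,4-dione (target)
Conditions: KOH, MeOH–H2O, rt; then dilute HCl, 0 °C
Reagents that add atoms: potassium hydroxide, [K+].[OH-]
Why: Regioselective saponification of a vinylogous ester by addition–elimination, known for 3-alkyl-2,5-dimethoxyquinones, where the methoxy group next to the alkyl chain is twisted out of conjugation and is displaced first, and the resulting hydroxyquinone anion shuts the ring down toward a second attack.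

**Compound list**
1 | (2E,4E)-hexa-2,4-dienal | C/C=C/C=C/C=O | starting material
2 | (4R,5E,7E)-nona-1,5,7-trien-4-yl diisopinocampheylborinate | C/C=C/C=C/[C@H](OB([C@H]1C[C@H]2C[C@@H]([C@@H]1C)C2(C)C)[C@H]1C[C@H]2C[C@@H]([C@@H]1C)C2(C)C)CC=C | intermediate
3 | (4R,5E,7E)-nona-1,5,7-trien-4-ol | C/C=C/C=C/[C@H](O)CC=C | intermediate
4 | tert-butyldimethyl[(4R,5E,7E)-nona-1,5,7-trien-4-yloxy]silane | C/C=C/C=C/[C@H](O[Si](C)(C)C(C)(C)C)CC=C | intermediate
5 | 1,2,4,5-tetramethoxybenzene | COc1cc(OC)c(OC)cc1OC | starting material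
6 | 2,3,5,6-tetramethoxyphenyllithium | [Li]c1c(OC)c(OC)cc(OC)c1OC | intermediate
7 | 2,3,5,6-tetramethoxybenzaldehyde | O=Cc1c(OC)c(OC)cc(OC)c1OC | intermediate
8 | ethyl acetoacetate | CCOC(=O)CC(C)=O | starting material
9 | ethyl 2-acetyl-3-(2,3,5,6-tetramethoxyphenyl)prop-2-enoate (E/Z mixture) | CCOC(=O)C(=Cc1c(OC)c(OC)cc(OC)c1OC)C(C)=O | intermediate
10 | ethyl 3-oxo-2-(2,3,5,6-tetramethoxybenzyl)butanoate (racemic) | CCOC(=O)C(Cc1c(OC)c(OC)cc(OC)c1OC)C(C)=O | intermediate
11 | ethyl (2E)-2-(2,3,5,6-tetramethoxybenzyl)-3-(trifluoromethylsulfonyloxy)but-2-enoate | FC(F)(F)S(=O)(=O)O/C(C)=C(/C(=O)OCC)Cc1c(OC)c(OC)cc(OC)c1OC | intermediate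
12 | 9-[(4R,5E,7E)-4-(tert-butyldimethylsilyloxy)nona-5,7-dien-1-yl]-9-borabicyclo[3.3.1]nonane | C/C=C/C=C/[C@H](O[Si](C)(C)C(C)(C)C)CCCB1C2CCCC1CCC2 | intermediate
13 | ethyl (2E,7R,8E,10E)-7-(tert-butyldimethylsilyloxy)-3-methyl-2-(2,3,5,6-tetramethoxybenzyl)dodeca-2,8,10-trienoate | C/C=C/C=C/[C@H](O[Si](C)(C)C(C)(C)C)CCC/C(C)=C(/C(=O)OCC)Cc1c(OC)c(OC)cc(OC)c1OC | intermediate
14 | (2E,7R,8E,10E)-7-(tert-butyldimethylsilyloxy)-3-methyl-2-(2,3,5,6-tetramethoxybenzyl)dodeca-2,8,10-trien-1-ol | C/C=C/C=C/[C@H](O[Si](C)(C)C(C)(C)C)CCC/C(C)=C(/CO)Cc1c(OC)c(OC)cc(OC)c1OC | intermediate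
15 | (2E,7R,8E,10E)-7-(tert-butyldimethylsilyloxy)-3-methyl-2-(2,3,5,6-tetramethoxybenzyl)dodeca-2,8,10-trienal | C/C=C/C=C/[C@H](O[Si](C)(C)C(C)(C)C)CCC/C(C)=C(/C=O)Cc1c(OC)c(OC)cc(OC)c1OC | intermediate
16 | trans-fused octalin aldehyde, (4R,5R,8S,9S,10S) in skeleton numbering | CC(C)(C)[Si](C)(C)O[C@@H]1CCC[C@@]2(C)[C@H]1C=C[C@H](C)[C@@]2(C=O)Cc1c(OC)c(OC)cc(OC)c1OC | intermediate
17 | trans-decalin aldehyde, (4R,5R,8S,9S,10S) | CC(C)(C)[Si](C)(C)O[C@@H]1CCC[C@@]2(C)[C@H]1CC[C@H](C)[C@@]2(C=O)Cc1c(OC)c(OC)cc(OC)c1OC | intermediate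
18 | (E)-N-tosylhydrazone of 17 | CC(C)(C)[Si](C)(C)O[C@@H]1CCC[C@@]2(C)[C@H]1CC[C@H](C)[C@@]2(/C=N/NS(=O)(=O)c3ccc(C)cc3)Cc3c(OC)c(OC)cc(OC)c3OC | intermediate
19 | N-(1,3,2-benzodioxaborol-2-yl) tosylhydrazine from 18 | CC(C)(C)[Si](C)(C)O[C@@H]1CCC[C@@]2(C)[C@H]1CC[C@H](C)[C@@]2(CN(NS(=O)(=O)c3ccc(C)cc3)B3Oc4ccccc4O3)Cc3c(OC)c(OC)cc(OC)c3OC | intermediate
20 | C9-methyl silyl ether, (4R,5R,8S,9R,10S) | CC(C)(C)[Si](C)(C)O[C@@H]1CCC[C@@]2(C)[C@H]1CC[C@H](C)[C@@]2(C)Cc1c(OC)c(OC)cc(OC)c1OC | intermediate
21 | decalin-4-ol, (4R,5R,8S,9R,10S) | O[C@@H]1CCC[C@@]2(C)[C@H]1CC[C@H](C)[C@@]2(C)Cc1c(OC)c(OC)cc(OC)c1OC | intermediate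
22 | decalin-4-one, (5R,8S,9R,10S) | O=C1CCC[C@@]2(C)[C@H]1CC[C@H](C)[C@@]2(C)Cc1c(OC)c(OC)cc(OC)c1OC | intermediate
23 | 4-methylidene decalin, (5S,8S,9R,10S) | C=C1CCC[C@@]2(C)[C@H]1CC[C@H](C)[C@@]2(C)Cc1c(OC)c(OC)cc(OC)c1OC | intermediate
24 | 2,5-dimethoxyquinone, (5S,8S,9R,10S) | C=C1CCC[C@@]2(C)[C@H]1CC[C@H](C)[C@@]2(C)CC1=C(OC)C(=O)C=C(OC)C1=O | intermediate
25 | 2-hydroxy-5-methoxyquinone CNP0109104.1, (5S,8S,9R,10S) | C=C1CCC[C@@]2(C)[C@H]1CC[C@H](C)[C@@]2(C)CC1=C(O)C(=O)C=C(OC)C1=O | target

**Totals**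
- Total step count: 18.
- Longest linear sequence: 16 steps (steps 3–18, from 5 to 25).

**Steps most likely to fail**

**Step 10.**
- *Risk:* The cycloaddition may be too slow at the fully substituted dienophile. Ionisation of the dienylic C4–O bond, E/Z isomerisation of the complexed enal or loss of endo selectivity could then take over.
- *Fallback:* It sets out from 4, 7 and 8 and comes back at 16. The benzyl group is left off the dienophile and is added after ring closure.
  - Compound 8 is converted with Tf2O and aq Me4NOH into ethyl (2E)-3-(trifluoromethylsulfonyloxy)but-2-enoate F1.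
  - F1 is coupled with borane 12 (from 4) as in step 7 to ethyl (2E,7R,8E,10E)-7-(tert-butyldimethylsilyloxy)-3-methyldodeca-2,8,10-trienoate F2.
  - i-Bu2AlH gives the trienol F3, and MnO2 gives the trisubstituted trienal F4.
  - The Me2AlCl-promoted cyclisation of this class of enal is well known and should give the C9–H octalin aldehyde F5 with the same ring fusion and the same C8 and C10 centres.
  - In parallel, 7 is reduced with NaBH4 to 2,3,5,6-tetramethoxybenzyl alcohol F6 and brominated with PBr3 to 2,3,5,6-tetramethoxybenzyl bromide F7.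
  - The potassium enolate of F5 (KH, THF) is C-alkylated with F7. The β face of the exocyclic enolate is screened by the C8 and C10 methyl groups, so the benzyl group should enter from the α face and give 16.

**Step 7.**
- *Risk:* The triflate may be lost through base-induced elimination to an allenoate, or through hydrolysis, before the slow coupling at the fully substituted carbon. Hydroboration may also stray onto the diene.
- *Fallback:* It sets out from 4 and 11 and comes back at 13. The union is made without base through an isolated organozinc precursor.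
  - Compound 4 is hydroborated and oxidised (9-BBN; NaOH, H2O2) to (4R,5E,7E)-4-(tert-butyldimethylsilyloxy)nona-5,7-dien-1-ol F8, which can be purified at this stage.
  - Appel iodination (I2, PPh3, imidazole) gives the primary iodide F9.
  - Zinc insertion (Zn, LiCl, THF) gives the alkylzinc iodide F10.
  - F10 couples with 11 under Pd(dppf)Cl2 catalysis in THF (Negishi coupling, retention of geometry) to give 13.

**Step 12.**
- *Risk:* Condensation may stall because the formyl group is buried between quaternary C9/C10 and the di-ortho-substituted benzyl group. Alternatively, the later collapse of the diazene may be diverted.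
- *Fallback:* It sets out from 17 and comes back at 20. The oxygen is removed by a radical path.
  - NaBH4 reduces 17 to the C9 hydroxymethyl decalin F11.
  - NaH, CS2 and MeI give its S-methyl xanthate F12.
  - Bu3SnH with AIBN in refluxing toluene (Barton–McCombie deoxygenation) delivers 20.

**Further compounds**
F1 | step 10 | ethyl (2E)-3-(trifluoromethylsulfonyloxy)but-2-enoate | FC(F)(F)S(=O)(=O)O/C(C)=C/C(=O)OCC
F2 | step 10 | ethyl (2E,7R,8E,10E)-7-(tert-butyldimethylsilyloxy)-3-methyldodeca-2,8,10-trienoate | C/C=C/C=C/[C@H](O[Si](C)(C)C(C)(C)C)CCC/C(C)=C/C(=O)OCC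
F3 | step 10 | (2E,7R,8E,10E)-7-(tert-butyldimethylsilyloxy)-3-methyldodeca-2,8,10-trien-1-ol | C/C=C/C=C/[C@H](O[Si](C)(C)C(C)(C)C)CCC/C(C)=C/CO
F4 | step 10 | (2E,7R,8E,10E)-7-(tert-butyldimethylsilyloxy)-3-methyldodeca-2,8,10-trienal | C/C=C/C=C/[C@H](O[Si](C)(C)C(C)(C)C)CCC/C(C)=C/C=O
F5 | step 10 | C9–H octalin aldehyde, (4R,5R,8S,9S,10S) | CC(C)(C)[Si](C)(C)O[C@@H]1CCC[C@@]2(C)[C@H]1C=C[C@H](C)[C@@H]2C=O
F6 | step 10 | 2,3,5,6-tetramethoxybenzyl alcohol | OCc1c(OC)c(OC)cc(OC)c1OC
F7 | step 10 | 2,3,5,6-tetramethoxybenzyl bromide | BrCc1c(OC)c(OC)cc(OC)c1OC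
F8 | step 7 | (4R,5E,7E)-4-(tert-butyldimethylsilyloxy)nona-5,7-dien-1-ol | C/C=C/C=C/[C@H](O[Si](C)(C)C(C)(C)C)CCCO
F9 | step 7 | tert-butyl[(2E,4E,6R)-9-iodonona-2,4-dien-6-yloxy]dimethylsilane | C/C=C/C=C/[C@H](O[Si](C)(C)C(C)(C)C)CCCI
F10 | step 7 | [(4R,5E,7E)-4-(tert-butyldimethylsilyloxy)nona-5,7-dien-1-yl]zinc iodide | C/C=C/C=C/[C@H](O[Si](C)(C)C(C)(C)C)CCC[Zn]I
F11 | step 12 | C9 hydroxymethyl decalin (17 with CH2OH in place of CHO) | CC(C)(C)[Si](C)(C)O[C@@H]1CCC[C@@]2(C)[C@H]1CC[C@H](C)[C@@]2(CO)Cc1c(OC)c(OC)cc(OC)c1OC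
F12 | step 12 | S-methyl xanthate of F11 | CC(C)(C)[Si](C)(C)O[C@@H]1CCC[C@@]2(C)[C@H]1CC[C@H](C)[C@@]2(COC(=S)SC)Cc1c(OC)c(OC)cc(OC)c1OC
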